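all flasks: solid substrate 0.050 M
- alder: second substrate 1.5 equiv; free enzyme 9.0 × 10⁻⁴ mol%; run made earlier
- ash: second substrate 1.5 equiv; free enzyme 0.0014 mol%; run made earlier
- flask: second substrate 1.50 equiv; free enzyme 0.0018 mol%

- alder (time / s: target / %, solid substrate / %): 15.0: 4.1, 95.2; 30.0: 7.0, 93.0; 40.0: 9.2, 90.3; 60.0: 13.3, 85.5; 80.0: 16.5, 82.5; 90.0: 18.7, 78.6
- ash (time / s: target / %, solid substrate / %): 10.0: 1.3, 98.4; 15.0: 1.2, 94.1; 25.0: 6.0, 93.5; 40.0: 9.0, 90.3; 60.0: 13.7, 84.4; 80.0: 18.2, 79.0; 90.0: 22.5, 76.7

(scatter of a reading: 1 percentage point)

- factor on the rate of making target when 50% of the solid substrate are converted (what has only dissolved counts as not reacted) if second substrate is charged twice over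
- factor on the rate when 50% of the solid substrate are converted (what has only dissolved counts as not reacted) if free enzyme is charged at 2.0 × 10⁻⁴ mol% instead

- solid substrate is a solid; its amount is given per volume of the solution
- at the start none of the solid substrate is in solution
- what has only dissolved of solid substrate counts as not reacted
- no earlier run changes the charge of second substrate; that part of a forecast is a guess

1. First instants. Add target and solid substrate in the last ash reading and 0.8 percentage points of the charge is left over, against a scatter of 1 point. So we read what stands dissolved as too small to see: solid substrate enters solution and is soon used.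

2. Middle. Taking the last two readings of each run from the origin, alder makes target at 0.00621 M min⁻¹ and ash at 0.00718 M min⁻¹. The rate grows by 1.16 while the loading grows by 1.56, which is less. We therefore reckon with two resistances in series, dissolving and enzyme turnover.

3. The two runs, with their scatter, give 5.5 × 10⁻⁴ mol%. This is the even loading, at which both resistances are equal. A flask with the same charges of solid substrate and second substrate then runs at the share loading/(loading + even loading) of a ceiling, here 0.00999 M min⁻¹.

4. Later. At 50% conversion, 50.0% of the charge is still unreacted, what has only dissolved counted with it, so we expect the same straight stretch. The flask's share is 76.7% and the low loading's is 26.7%, so our factor is 0.349, lower than the forecast's 0.4. For doubling, we share the forecast's guess of 1.1: “Doubling the second substrate should barely help while dissolution limits the rate.”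

5. The flask gives 1.00 for doubling and 0.394 for the low loading.

    solid substrate ⇌ starting material, rate k1*(cs1 - [starting material]) while solid is left; crystals form when [starting material] > cs1 (solubility = 3.50 mM, k = 0.0474 s⁻¹)
    second complex → free enzyme + target (k = 78300 s⁻¹)
    starting material + free enzyme ⇌ first complex (K = 25.0 M⁻¹, k = 1.09 × 10⁷ M⁻¹ s⁻¹)
    first product → by-product carried off (k = 0.0426 s⁻¹)
    first complex ⇌ loaded enzyme + first product (K = 1.39 M, k = 9970 s⁻¹)
    second substrate + loaded enzyme ⇌ second complex (K = 12.8 M⁻¹, k = 7.13 × 10⁶ M⁻¹ s⁻¹)

At 2.00 min, the flask held free enzyme, the resting state, at 98.0% of the catalyst and starting material at 1.27% of the charge. By the even loading, the ceiling times the share gives this flask 0.00766 M min⁻¹, against its 0.00815 M min⁻¹. At 2.0 × 10⁻⁴ mol%, the same reckoning gives 0.00267 M min⁻¹, and the factor found above on the flask's rate gives 0.00321 M min⁻¹.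

(The numbers in the tables come from a simulation for substances that don't exist.)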